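The readings are simulated for an exercise, and the scatter is random.

Late in Tuesday's run the target and the other capture product stand nearly level, and the reckoning here rests on that late ratio.

the same everywhere: substrate 10 mM

| flask | second nucleophile | gas | remark | time |
|---|---|---|---|---|
| Tuesday's | 7.5 mM | 5 mM (held) | run made earlier |  |
| flask | 15.0 mM | 5.0 mM (held) |  | 10 min |

Tuesday's run (percent of the substrate charged)

| time / s | target / % | other capture product / % | substrate / % |
|---|---|---|---|
| 10.0 | 23.8 | 35.6 | 37.2 |
| 15.0 | 32.5 | 41.0 | 21.3 |
| 20.0 | 38.2 | 41.7 | 13.1 |
| 30.0 | 43.2 | 43.4 | 3.8 |
| 50.0 | 45.7 | 43.6 | 0.8 |
| 80.0 | 46.2 | 43.2 | 0.2 |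
| 120 | 44.9 | 43.3 | 0.9 |

(each reading ± 0.5 percentage points)

- at the start none of the gas is in solution

1. ratio of target to other capture product at 0.20 s
2. ratio of target to other capture product at 10 min

Start with the main step alone. The substrate falls first order, so two of Tuesday's readings give its rate constant and lifetime:

k = ln(substrate at 10.0 s / substrate at 20.0 s) / elapsed time = 0.104 /s

lifetime = 1/k = 9.58 s

The asked 10 min lies far beyond that lifetime, so it belongs with the late readings.

Add capture by the second nucleophile, and the substrate lost turns up as other capture product. Then add the gas, taken here as the source of the target. None is dissolved at the start, so the two captures compete on shifting terms: the rate ratio at a moment should go as dissolved gas over second nucleophile, and it drifts upward. On Tuesday the other capture product moves from 41.7% to 43.4% between 20.0 s and 30.0 s, while substrate falls from 13.1% to 3.8%.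

For a first estimate, with the gas held alike, this reckoning assumes that one number read on Tuesday can be taken over to this flask: the capture index, a working selectivity factor, which is the accumulated target-to-other ratio at a given time times the equivalents of second nucleophile charged. This is an assumption to be tested, since the ratio is accumulated and the second nucleophile is used up as the run goes on.

index, Tuesday, mean of the last three readings = 0.789

index, Tuesday, at 10.0 s = 0.501; at 15.0 s = 0.595

late ratio, this flask = index / 1.50 = 0.526

Tuesday's index rose faster on average before 10.0 s than after it, so a straight chord from zero, with the index again taken over, gives a low estimate of the early ratio: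

early ratio, this flask, low estimate = 0.00669

The forecast stands at 0.007 and 0.55, its late value a little above this reckoning, with the caution “This assignment is inferred, not proven.”

The flask gives 0.0198 at 0.20 s and 0.612 at 10 min, the first above the low estimate by a factor of 2.96.

    first nucleophile + intermediate → target (k = 10600 /M/s)
    substrate + target → side product (k = 3.04 /M/s)
    substrate → intermediate (k = 0.0978 /s)
    second nucleophile + intermediate → other capture product (k = 1770 /M/s)
    gas ⇌ first nucleophile, rate k5*(csat - [first nucleophile]) (kL = 0.0893 /s)

At 10.0 min the flask holds 35.0% target, 57.1% other capture product and 7.86% side product, which counts as two. The index of this flask is 0.918, higher than the 0.789 read on Tuesday, so the index did not carry over unchanged. In the neighbour flask with 60 mM of second nucleophile, Tuesday's index gives a late ratio of 0.131; the computed value there is 0.189, higher than that estimate.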